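A direct plan would C-acylate 2-methylphloroglucinol and phloroglucinol with butanoyl chloride to ketones A1 and A4. It would O-methylate A1 between the C-methyl and butanoyl groups to give A2 and, separately, para to the ketone to give A3. It would then join A2 and A3 in turn to A4 by two Mannich/ortho-quinone methide benzylations through dimer A5.
Its weakest steps would be the methylation to A2, whose hydroxyl is chelated, hindered and less acidic than the para one; the first benzylation of A4, in which two equivalent free ring carbons would let double benzylation compete; and the benzylation of A5 by the Mannich base of A3, in which base could reopen the first bridge and scramble the rings.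

The route rests on building ring C last from an open poly-β-carbonyl chain. Ring C is the enol form of a 2-butanoylcyclohexane-1,3,5-trione with a mirror plane through C-1 and C-4: C-2 to C-6 would come from dimethyl 3-oxopentanedioate, onto which rings A and B are grafted as salicylaldehydes (coumarin formation, then hydrogenation), and C-1 with its butanoyl group from 3-oxohexanoate. In one operation the key step would open both aryl lactones by a decarboxylative [5+1] double Claisen condensation, closing ring C and freeing the phenols beside both bridges. No phloroglucinol is benzylated, no bridge exists before the last step, and each methoxy group is set by ordinary methylation para to a carbonyl group.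

Key step: step 11

Remarks. Ring C is numbered C-1 (butanoyl), C-2, C-4, C-6 (OH), C-3 and C-5 (bridges). Ring A is the outer ring with OMe between C-methyl and butanoyl; ring B is the outer ring with OMe between C-methyl and bridge. Assumption: in steps 8 and 9 the ring A lactone is drawn through the hydroxyl next to the C-methyl group (the one not chelated to the ketone); the other lactone regioisomer would give the same product in step 11, where that oxygen is set free. The target has no stereocentre.

Step 1
Reactants: 1 2-methylbenzene-1,3,5-triol (2-methylphloroglucinol); 2 butanoyl chloride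
Product: 3 1-(2,4,6-trihydroxy-3-methylphenyl)butan-1-one
Conditions: AlCl3 (3.5 equiv), PhNO2–CH2Cl2, 0 → 45 °C; ice/2 M HCl
Reagents that add atoms: none
Why: Friedel–Crafts C-acylation; the two free ring carbons of 1 are equivalent and the chelated ketone deactivates the ring against a second acylation.

Step 2
Reactants: 3 1-(2,4,6-trihydroxy-3-methylphenyl)butan-1-one
Product: 4 1-(2,6-dihydroxy-4-methoxy-3-methylphenyl)butan-1-one (aspidinol)
Conditions: Me2SO4 (1.0 equiv), K2CO3 (1.0 equiv), acetone, rt
Reagents that add atoms: dimethyl sulfate, COS(=O)(=O)OC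
Why: Williamson O-methylation of the mono-phenoxide; the hydroxyl para to the ketone is the most acidic and the least engaged in hydrogen bonding to the carbonyl oxygen, so one equivalent of base and Me2SO4 should methylate it (standard para-selective etherification of acylphloroglucinols).

Step 3
Reactants: 4 1-(2,6-dihydroxy-4-methoxy-3-methylphenyl)butan-1-one
Product: 5 3-butanoyl-2,4-dihydroxy-6-methoxy-5-methylbenzaldehyde (ring B aldehyde)
Conditions: POCl3 (1.2 equiv), DMF (1.5 equiv), EtOAc, 0 °C → rt; then H2O, 50 °C
Reagents that add atoms: N,N-dimethylformamide, CN(C)C=O; water, O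
Why: Vilsmeier–Haack formylation at the single free ring carbon (between OMe and OH); hydrolysis of the iminium salt also cleaves any aryl formate.

Step 4
Reactants: 5 3-butanoyl-2,4-dihydroxy-6-methoxy-5-methylbenzaldehyde; 6 dimethyl 3-oxopentanedioate
Product: 7 methyl 3-(8-butanoyl-7-hydroxy-5-methoxy-6-methyl-2-oxo-2H-chromen-3-yl)-3-oxopropanoate
Conditions: 6 (3 equiv), piperidine (0.2 equiv), AcOH (0.2 equiv), MeOH, 50 °C
Reagents that add atoms: none
Why: Knoevenagel condensation followed by lactonisation (coumarin synthesis); one doubly activated methylene of 6 condenses with the aldehyde, the only ortho hydroxyl closes onto the cis ester with loss of methanol, and the excess of 6 should suppress condensation at its second methylene.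

Step 5
Reactants: 1 2-methylbenzene-1,3,5-triol
Product: 8 2,4,6-trihydroxy-3-methylbenzaldehyde
Conditions: POCl3 (1.1 equiv), DMF (1.2 equiv), EtOAc, 0 °C → rt; then H2O, 50 °C
Reagents that add atoms: N,N-dimethylformamide, CN(C)C=O; water, O
Why: Vilsmeier–Haack formylation; the two free ring carbons of 1 are equivalent and the iminium salt, which separates from the medium, should resist a second formylation.

Step 6
Reactants: 8 2,4,6-trihydroxy-3-methylbenzaldehyde
Product: 9 2,6-dihydroxy-4-methoxy-3-methylbenzaldehyde
Conditions: Me2SO4 (1.0 equiv), K2CO3 (1.0 equiv), acetone, 0 °C → rt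
Reagents that add atoms: dimethyl sulfate, COS(=O)(=O)OC
Why: Williamson O-methylation, para-selective as in step 2 but now steered by the formyl group, so that the methoxy group lands on the oxygen that will lie between the C-methyl and the later butanoyl group.

Step 7
Reactants: 9 2,6-dihydroxy-4-methoxy-3-methylbenzaldehyde; 2 butanoyl chloride
Product: 10 3-butanoyl-2,6-dihydroxy-4-methoxy-5-methylbenzaldehyde (ring A aldehyde)
Conditions: 2 (1.3 equiv), TiCl4 (3 equiv), CH2Cl2, 0 → 40 °C; 1 M HCl
Reagents that add atoms: none
Why: Friedel–Crafts C-acylation of the titanium phenoxide at the only free ring carbon, which is ortho/para to all three oxygens and meta to the formyl group; TiCl4 is chosen because it should not cleave the methyl ether that ends up ortho to the new ketone.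

Step 8
Reactants: 7 methyl 3-(8-butanoyl-7-hydroxy-5-methoxy-6-methyl-2-oxo-2H-chromen-3-yl)-3-oxopropanoate; 10 3-butanoyl-2,6-dihydroxy-4-methoxy-5-methylbenzaldehyde
Product: 11 8-butanoyl-3-[(6-butanoyl-5-hydroxy-7-methoxy-8-methyl-2-oxo-2H-chromen-3-yl)carbonyl]-7-hydroxy-5-methoxy-6-methyl-2H-chromen-2-one (unsymmetrical 3,3'-carbonylbiscoumarin)
Conditions: piperidine (0.3 equiv), AcOH (0.3 equiv), MeCN, 80 °C
Reagents that add atoms: none
Why: Second Knoevenagel condensation–lactonisation at the remaining active methylene of 7 (the known route to unsymmetrical 3,3'-carbonylbiscoumarins); the unchelated hydroxyl next to the C-methyl group should close the lactone with loss of methanol.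

Step 9
Reactants: 11 the unsymmetrical 3,3'-carbonylbiscoumarin
Product: 12 8-butanoyl-3-[(6-butanoyl-5-hydroxy-7-methoxy-8-methyl-2-oxo-3,4-dihydro-2H-chromen-3-yl)carbonyl]-7-hydroxy-5-methoxy-6-methyl-3,4-dihydro-2H-chromen-2-one (mixture of epimers at the two lactone α-carbons and of enol forms)
Conditions: H2 (3 atm), 10% Pd/C, THF–EtOAc, rt
Reagents that add atoms: none
Why: Catalytic hydrogenation of the two coumarin C-3/C-4 double bonds, each activated by lactone and ketone, while the chelated aryl ketones should survive; the two new α-stereocentres are not controlled (epimerisable β-keto lactone) and both are destroyed in step 11.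

Step 10
Reactants: 13 ethyl 3-oxohexanoate
Product: 14 potassium 3-oxohexanoate
Conditions: KOH (1.0 equiv), H2O–EtOH, 0 °C → rt; evaporation, drying in vacuo
Reagents that add atoms: potassium hydroxide, [K+].[OH-]
Why: Ester saponification; the β-keto acid is kept as its potassium salt, which does not decarboxylate on storage.

Step 11
Reactants: 12 the bis(dihydrocoumarinyl) ketone; 14 potassium 3-oxohexanoate
Product: 17 1-[3-[(3-butanoyl-2,6-dihydroxy-4-methoxy-5-methylphenyl)methyl]-5-[(3-butanoyl-2,4-dihydroxy-6-methoxy-5-methylphenyl)methyl]-2,4,6-trihydroxyphenyl]butan-1-one (CNP0171986.0), via C-acylated keto acid 15 (not isolated), via open-chain triketone lactone 16 (not isolated)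
Conditions: 14 (3 equiv), MgCl2 (5 equiv), Et3N (8 equiv), THF–MeCN, argon, 0 → 50 °C; then 1 M HCl, 0 °C
Reagents that add atoms: none
Why: Proposed new method: the magnesium enolate of 14 (a soft carbon nucleophile that plays the part of a biosynthetic extender unit) should be C-acylated by the ring B lactone of 12, an aryl ester whose leaving phenoxide is chelated to the neighbouring butanoyl group, either by direct addition–elimination or, from the lactone enolate, by E1cB loss of phenoxide and capture of the acylketene, giving keto acid 15; loss of CO2 from this 2-acyl-3-oxo acid gives triketone 16, whose methylene carbon between two ketones (the future C-1) attacks the remaining ring A lactone carbonyl (the future C-2) and expels the second phenoxide. The closest known reaction types are the magnesium-mediated decarboxylative Claisen acylation of malonic half-esters and 3-oxo acids with activated acyl donors and the biomimetic Claisen cyclisation of 3,5,7-trioxoalkanoates and their 2-pyranones to acylphloroglucinols. Ring C is closed by a 6-exo-trig Claisen (Dieckmann-type) attack that forms C-1–C-2 after the intermolecular formation of C-1–C-6, and enolisation of the cyclohexane-1,3,5-trione to the aromatic triol makes the closure irreversible. No stereocentre is formed, and the two uncontrolled lactone α-carbons of 12 end as the aromatic carbons C-3 and C-5. The step needs C- over O-acylation and Claisen over aldol closure: the aldol alternative (C-3 onto the side-chain ketone) would create a quaternary carbon that cannot aromatise and so stays reversible, a 2-pyranone from O-acylation can reopen by return of the phenoxide, triethylamine does not enolise the aryl butanoyl ketones, and because ring C has a mirror plane through C-1 and C-4 it does not matter which lactone is opened first.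

**Compound list**

1 | 2-methylbenzene-1,3,5-triol (2-methylphloroglucinol) | Cc1c(O)cc(O)cc1O | starting material
2 | butanoyl chloride | CCCC(=O)Cl | starting material
3 | 1-(2,4,6-trihydroxy-3-methylphenyl)butan-1-one | CCCC(=O)c1c(O)cc(O)c(C)c1O | intermediate
4 | 1-(2,6-dihydroxy-4-methoxy-3-methylphenyl)butan-1-one (aspidinol) | CCCC(=O)c1c(O)cc(OC)c(C)c1O | intermediate
5 | 3-butanoyl-2,4-dihydroxy-6-methoxy-5-methylbenzaldehyde (ring B aldehyde) | CCCC(=O)c1c(O)c(C=O)c(OC)c(C)c1O | intermediate
6 | dimethyl 3-oxopentanedioate | COC(=O)CC(=O)CC(=O)OC | starting material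
7 | methyl 3-(8-butanoyl-7-hydroxy-5-methoxy-6-methyl-2-oxo-2H-chromen-3-yl)-3-oxopropanoate | COC(=O)CC(=O)C1=Cc2c(OC)c(C)c(O)c(C(=O)CCC)c2OC1=O | intermediate
8 | 2,4,6-trihydroxy-3-methylbenzaldehyde | Cc1c(O)cc(O)c(C=O)c1O | intermediate
9 | 2,6-dihydroxy-4-methoxy-3-methylbenzaldehyde | COc1cc(O)c(C=O)c(O)c1C | intermediate
10 | 3-butanoyl-2,6-dihydroxy-4-methoxy-5-methylbenzaldehyde (ring A aldehyde) | CCCC(=O)c1c(OC)c(C)c(O)c(C=O)c1O | intermediate
11 | 8-butanoyl-3-[(6-butanoyl-5-hydroxy-7-methoxy-8-methyl-2-oxo-2H-chromen-3-yl)carbonyl]-7-hydroxy-5-methoxy-6-methyl-2H-chromen-2-one | CCCC(=O)c1c(O)c(C)c(OC)c2C=C(C(=O)C3=Cc4c(O)c(C(=O)CCC)c(OC)c(C)c4OC3=O)C(=O)Oc12 | intermediate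
12 | 8-butanoyl-3-[(6-butanoyl-5-hydroxy-7-methoxy-8-methyl-2-oxo-3,4-dihydro-2H-chromen-3-yl)carbonyl]-7-hydroxy-5-methoxy-6-methyl-3,4-dihydro-2H-chromen-2-one (both α-carbons uncontrolled, mixture of epimers) | CCCC(=O)c1c(O)c(C)c(OC)c2CC(C(=O)C3Cc4c(O)c(C(=O)CCC)c(OC)c(C)c4OC3=O)C(=O)Oc12 | intermediate
13 | ethyl 3-oxohexanoate | CCCC(=O)CC(=O)OCC | starting material
14 | potassium 3-oxohexanoate | CCCC(=O)CC(=O)[O-].[K+] | intermediate
15 | 2-butanoyl-4-[(3-butanoyl-2,4-dihydroxy-6-methoxy-5-methylphenyl)methyl]-5-(6-butanoyl-5-hydroxy-7-methoxy-8-methyl-2-oxo-3,4-dihydro-2H-chromen-3-yl)-3,5-dioxopentanoic acid (stereocentres uncontrolled, mixture) | CCCC(=O)C(C(=O)O)C(=O)C(Cc1c(O)c(C(=O)CCC)c(O)c(C)c1OC)C(=O)C1Cc2c(O)c(C(=O)CCC)c(OC)c(C)c2OC1=O | intermediate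
16 | 6-butanoyl-3-{2-[(3-butanoyl-2,4-dihydroxy-6-methoxy-5-methylphenyl)methyl]-3,5-dioxooctanoyl}-5-hydroxy-7-methoxy-8-methyl-3,4-dihydro-2H-chromen-2-one (stereocentres uncontrolled, mixture) | CCCC(=O)CC(=O)C(Cc1c(O)c(C(=O)CCC)c(O)c(C)c1OC)C(=O)C1Cc2c(O)c(C(=O)CCC)c(OC)c(C)c2OC1=O | intermediate
17 | 1-[3-[(3-butanoyl-2,6-dihydroxy-4-methoxy-5-methylphenyl)methyl]-5-[(3-butanoyl-2,4-dihydroxy-6-methoxy-5-methylphenyl)methyl]-2,4,6-trihydroxyphenyl]butan-1-one (CNP0171986.0, achiral) | CCCC(=O)c1c(O)c(Cc2c(O)c(C)c(OC)c(C(=O)CCC)c2O)c(O)c(Cc2c(O)c(C(=O)CCC)c(O)c(C)c2OC)c1O | target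

Total step count: 11. Longest linear sequence: 7 steps (1, 2, 3, 4, 8, 9, 11).

Steps most likely to fail

Step 11 (the step labelled as a proposed new method). The enolised β-keto lactones of 12 may not transfer their acyl groups to carbon, or O-acylation may divert the chain into a 2-pyranone that does not go on to the Claisen closure. The fallback uses known chemistry, sets out from aldehydes 10 and 5 and returns at 17. NaBH4 in MeOH at 0 °C would reduce only the formyl groups, giving 1-[2,4-dihydroxy-3-(hydroxymethyl)-6-methoxy-5-methylphenyl]butan-1-one F1 from 10 and 1-[2,6-dihydroxy-3-(hydroxymethyl)-4-methoxy-5-methylphenyl]butan-1-one F2 from 5. F1, warmed in aqueous AcOH/NaOAc with an excess of commercial 1-(2,4,6-trihydroxyphenyl)butan-1-one F3, would lose water to its ortho-quinone methide and benzylate F3 (Friedel–Crafts type) to 1-[3-[(3-butanoyl-2,6-dihydroxy-4-methoxy-5-methylphenyl)methyl]-2,4,6-trihydroxyphenyl]butan-1-one F4. F4 and F2 under the same conditions would give 17.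

Step 7. The Lewis acid may be tied up by the formyl and hydroxyl groups so that C-acylation stalls, the methyl ether ortho to the new ketone may be lost by chelation-assisted demethylation, or the formyl group may be displaced by ipso attack. The fallback sets out from 9 and returns at 10. O-Butanoylation of the unhindered hydroxyl (2, Et3N, CH2Cl2, 0 °C) would give 2-formyl-3-hydroxy-5-methoxy-4-methylphenyl butanoate F5. A photo-Fries rearrangement (254 nm, MeCN), with no Lewis acid present, would then move the acyl group to the only free ring carbon, ortho to the ester oxygen.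

Step 8. Condensation of the hindered, electron-rich aldehyde 10 may be slow enough that 7 is consumed by Michael self-condensation (its methylene carbon adding to coumarin C-4 of a second molecule). The fallback sets out from 7 and returns at 12. Hydrogenation of 7 first (H2, Pd/C) would give methyl 3-(8-butanoyl-7-hydroxy-5-methoxy-6-methyl-2-oxo-3,4-dihydro-2H-chromen-3-yl)-3-oxopropanoate F6, which has no Michael acceptor. Knoevenagel condensation–lactonisation of F6 with 10 would give 6-butanoyl-3-[(8-butanoyl-7-hydroxy-5-methoxy-6-methyl-2-oxo-3,4-dihydro-2H-chromen-3-yl)carbonyl]-5-hydroxy-7-methoxy-8-methyl-2H-chromen-2-one F7, and hydrogenation of F7 would give 12.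

**Further compounds**

F1 | step 11 | 1-[2,4-dihydroxy-3-(hydroxymethyl)-6-methoxy-5-methylphenyl]butan-1-one | CCCC(=O)c1c(OC)c(C)c(O)c(CO)c1O
F2 | step 11 | 1-[2,6-dihydroxy-3-(hydroxymethyl)-4-methoxy-5-methylphenyl]butan-1-one | CCCC(=O)c1c(O)c(CO)c(OC)c(C)c1O
F3 | step 11 | 1-(2,4,6-trihydroxyphenyl)butan-1-one | CCCC(=O)c1c(O)cc(O)cc1O
F4 | step 11 | 1-[3-[(3-butanoyl-2,6-dihydroxy-4-methoxy-5-methylphenyl)methyl]-2,4,6-trihydroxyphenyl]butan-1-one | CCCC(=O)c1c(O)cc(O)c(Cc2c(O)c(C)c(OC)c(C(=O)CCC)c2O)c1O
F5 | step 7 | 2-formyl-3-hydroxy-5-methoxy-4-methylphenyl butanoate | CCCC(=O)Oc1cc(OC)c(C)c(O)c1C=O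
F6 | step 8 | methyl 3-(8-butanoyl-7-hydroxy-5-methoxy-6-methyl-2-oxo-3,4-dihydro-2H-chromen-3-yl)-3-oxopropanoate | COC(=O)CC(=O)C1Cc2c(OC)c(C)c(O)c(C(=O)CCC)c2OC1=O
F7 | step 8 | 6-butanoyl-3-[(8-butanoyl-7-hydroxy-5-methoxy-6-methyl-2-oxo-3,4-dihydro-2H-chromen-3-yl)carbonyl]-5-hydroxy-7-methoxy-8-methyl-2H-chromen-2-one | CCCC(=O)c1c(O)c(C)c(OC)c2CC(C(=O)C3=Cc4c(O)c(C(=O)CCC)c(OC)c(C)c4OC3=O)C(=O)Oc12
A1 | direct plan | 1-(2,4,6-trihydroxy-3-methylphenyl)butan-1-one | CCCC(=O)c1c(O)cc(O)c(C)c1O
A2 | direct plan | 1-(4,6-dihydroxy-2-methoxy-3-methylphenyl)butan-1-one | CCCC(=O)c1c(O)cc(O)c(C)c1OC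
A3 | direct plan | 1-(2,6-dihydroxy-4-methoxy-3-methylphenyl)butan-1-one | CCCC(=O)c1c(O)cc(OC)c(C)c1O
A4 | direct plan | 1-(2,4,6-trihydroxyphenyl)butan-1-one | CCCC(=O)c1c(O)cc(O)cc1O
A5 | direct plan | 1-[3-[(3-butanoyl-2,6-dihydroxy-4-methoxy-5-methylphenyl)methyl]-2,4,6-trihydroxyphenyl]butan-1-one | CCCC(=O)c1c(O)cc(O)c(Cc2c(O)c(C)c(OC)c(C(=O)CCC)c2O)c1O
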